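**Strategy.** The route rests on making the seven-membered lactone (C16, O, C12, C13, C14, C1, C15) without ever acylating the tertiary C12 hydroxyl. A C12,C13-diol, both oxygens in place and C12 already configured, is converted into a 2-methylene-1,3-dioxolane carrying a (Z)-alkenyl group on C13. Its Claisen ring expansion forms the C15–C1 bond, turns the dioxolane into the lactone with the C12–O bond intact, and creates C1 by chirality transfer from the sacrificial C13 carbinol. The precursor is an open-chain allylic diol assembled from two epoxy-alcohol-derived fragments; the 14-membered carbocycle is closed afterwards at C8–C9.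

Key step: step 18

Remark (numbering, geometry, descriptors): atoms carry cembrane numbers of the target — lactone C16(=O)–O–C12, C15(=C17H2), ring CH C1, 3,4-diol, C7=C8, 11-OH, methyls C18/C19/C20 on C4/C8/C12. The SMILES places C6 and C9 cis on C7=C8, so the route is planned for (7Z) and for (1R,3R,4S,11S,12R). Descriptors given for 19–32 are those of each compound itself.

**Fragment A (C14, C1–C8, C18, C19)**

Step 1
Reactants: 1 geraniol
Product: 2 [(2R,3R)-3-methyl-3-(4-methylpent-3-en-1-yl)oxiran-2-yl]methanol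
Conditions: Ti(OiPr)4 (5 mol %), D-(−)-diethyl tartrate (7 mol %), t-BuOOH, 4 Å MS, CH2Cl2, −20 °C
Reagents that add atoms: tert-butyl hydroperoxide, CC(C)(C)OO
Why: Sharpless asymmetric epoxidation of the allylic alcohol with the D-tartrate should give the (2R,3R)-epoxide, fixing the C3–O bond of the target and leaving the remote trisubstituted alkene untouched.

Step 2
Reactants: 2 [(2R,3R)-3-methyl-3-(4-methylpent-3-en-1-yl)oxiran-2-yl]methanol
Product: 3 (2R,3S)-1,2-dihydroxy-3,7-dimethyloct-6-en-3-yl benzoate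
Conditions: Ti(OiPr)4 (1.5 equiv), PhCO2H, CH2Cl2, rt
Reagents that add atoms: benzoic acid, OC(=O)c1ccccc1
Why: Titanium-mediated opening of a 2,3-epoxy alcohol at C-3 (here the tertiary carbon, future C4) with inversion should give the anti C3/C4 dioxygenation of the target (C4 = S) while C3 keeps its epoxide oxygen.

Step 3
Reactants: 3 (2R,3S)-1,2-dihydroxy-3,7-dimethyloct-6-en-3-yl benzoate
Product: 5 (2S)-6-methyl-2-[(2R)-oxiran-2-yl]hept-5-en-2-ol, via primary tosylate 4 (not isolated)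
Conditions: TsCl, Et3N, Bu2SnO (cat.), CH2Cl2, 0 °C; then K2CO3, MeOH, 0 °C → rt
Reagents that add atoms: none
Why: Tin-catalysed sulfonylation is selective for the primary hydroxyl, and base then closes the terminal epoxide by intramolecular Williamson displacement (C3 retained) while methanolysing the benzoate.

Step 4
Reactants: 5 (2S)-6-methyl-2-[(2R)-oxiran-2-yl]hept-5-en-2-ol
Product: 6 (4R,5S)-5,9-dimethyldec-8-en-1-yne-4,5-diol
Conditions: HC≡CLi·H2NCH2CH2NH2, DMSO, rt
Reagents that add atoms: lithium acetylide–ethylenediamine complex, [Li]C#C.NCCN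
Why: SN2 opening of the terminal epoxide by acetylide at the CH2 terminus should install C1/C14 and release the C3 hydroxyl with retention.

Step 5
Reactants: 6 (4R,5S)-5,9-dimethyldec-8-en-1-yne-4,5-diol
Product: 7 (4S,5R)-2,2,4-trimethyl-4-(4-methylpent-3-en-1-yl)-5-(prop-2-yn-1-yl)-1,3-dioxolane
Conditions: Me2C(OMe)2, PPTS (cat.), CH2Cl2, rt
Reagents that add atoms: 2,2-dimethoxypropane, COC(C)(C)OC
Why: Acid-catalysed transacetalisation protects the secondary/tertiary 1,2-diol as its acetonide.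

Step 6
Reactants: 7 (4S,5R)-2,2,4-trimethyl-4-(4-methylpent-3-en-1-yl)-5-(prop-2-yn-1-yl)-1,3-dioxolane
Product: 9 3-[(4S,5R)-2,2,4-trimethyl-5-(prop-2-yn-1-yl)-1,3-dioxolan-4-yl]propanal, via ozonide 8 (not isolated)
Conditions: O3, CH2Cl2, −78 °C (Sudan III end point); then Me2S, −78 °C → rt
Reagents that add atoms: ozone, [O-][O+]=O
Why: Ozonolysis should cleave the electron-rich trisubstituted alkene far faster than the terminal alkyne, giving the C7 aldehyde.

Step 7
Reactants: 9 3-[(4S,5R)-2,2,4-trimethyl-5-(prop-2-yn-1-yl)-1,3-dioxolan-4-yl]propanal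
Product: 10 (4S,5R)-4-[(3Z)-4-iodopent-3-en-1-yl]-2,2,4-trimethyl-5-(prop-2-yn-1-yl)-1,3-dioxolane
Conditions: [Ph3PCH(I)CH3]I, NaHMDS, THF, −78 °C; then 9, −78 → −20 °C
Reagents that add atoms: (1-iodoethyl)triphenylphosphonium iodide, CC(I)[P+](c1ccccc1)(c1ccccc1)c1ccccc1.[I-]
Why: Stork–Zhao-type Wittig olefination with the α-iodo ylide should give the (Z)-2-iodoalkene (iodine cis to the chain), which fixes the later C7=C8 geometry and brings in C8 and C19.

**Fragment B (C9–C13, C20)**

Step 8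
Reactants: 11 acrolein; 12 ethyl 2-(triphenyl-λ5-phosphanylidene)propanoate
Product: 13 ethyl (2E)-2-methylpenta-2,4-dienoate
Conditions: CH2Cl2, 0 °C → rt
Reagents that add atoms: none
Why: Wittig olefination with a stabilised ylide should give the (E)-trisubstituted enoate, the future E-C11=C12 unit.

Step 9
Reactants: 13 ethyl (2E)-2-methylpenta-2,4-dienoate
Product: 14 (2E)-2-methylpenta-2,4-dien-1-ol
Conditions: DIBAL-H, CH2Cl2, −78 °C
Reagents that add atoms: none
Why: DIBAL-H reduces the conjugated ester in 1,2-fashion to the allylic alcohol.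

Step 10
Reactants: 14 (2E)-2-methylpenta-2,4-dien-1-ol
Product: 15 [(2R,3R)-3-ethenyl-2-methyloxiran-2-yl]methanol
Conditions: Ti(OiPr)4 (10 mol %), D-(−)-diethyl tartrate (12 mol %), t-BuOOH, 4 Å MS, CH2Cl2, −20 °C
Reagents that add atoms: tert-butyl hydroperoxide, CC(C)(C)OO
Why: Sharpless asymmetric epoxidation is specific for the allylic-alcohol alkene and sets the C12–O bond (the future lactone oxygen) in its final configuration.

Step 11
Reactants: 15 [(2R,3R)-3-ethenyl-2-methyloxiran-2-yl]methanol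
Product: 16 (3S,4R)-4,5-dihydroxy-4-methylpent-1-en-3-yl 2,2-dimethylpropanoate
Conditions: Ti(OiPr)4 (1.5 equiv), t-BuCO2H, CH2Cl2, 0 °C → rt
Reagents that add atoms: pivalic acid, CC(C)(C)C(O)=O
Why: Titanium-mediated opening at C-3 (allylic C11) with inversion should give (11S) and the anti C11/C12 pattern, the C12–O bond staying untouched.

Step 12
Reactants: 16 (3S,4R)-4,5-dihydroxy-4-methylpent-1-en-3-yl 2,2-dimethylpropanoate
Product: 17 (3S,4S)-4-hydroxy-4-methyl-5-oxopent-1-en-3-yl 2,2-dimethylpropanoate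
Conditions: SO3·pyridine, DMSO, i-Pr2NEt, CH2Cl2, 0 °C
Reagents that add atoms: none
Why: Parikh–Doering oxidation converts only the primary alcohol to the aldehyde and, unlike periodate-type or hypervalent-iodine oxidants, cannot cleave the 1,2-diol.

**Union and endgame**

Step 13
Reactants: 10 (4S,5R)-4-[(3Z)-4-iodopent-3-en-1-yl]-2,2,4-trimethyl-5-(prop-2-yn-1-yl)-1,3-dioxolane; 17 (3S,4S)-4-hydroxy-4-methyl-5-oxopent-1-en-3-yl 2,2-dimethylpropanoate
Product: 19 (3R,4S,11S,12R,13S)-propargylic 12,13-diol (C14≡C1 alkyne; 11-OPiv; C9=C10 vinyl; 3,4-acetonide; (7Z)-8-iodide), via alkynylmagnesium bromide 18 (not isolated)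
Conditions: 10 (2.1 equiv), EtMgBr, THF, 40 °C; then 17, THF, −78 → −40 °C; aq. NH4Cl (excess 10 recovered)
Reagents that add atoms: none
Why: Cram-chelate addition: the magnesium alkoxide of the tertiary C12–OH chelates the aldehyde, and the acetylide should attack from the methyl face, away from the CH(OPiv)vinyl group, giving the syn (13S) diol.

Step 14
Reactants: 19 (3R,4S,11S,12R,13S)-propargylic 12,13-diol
Product: 20 (3R,4S,11S,12R,13S)-(Z)-allylic 12,13-diol (cis C14=C1)
Conditions: H2 (1 atm), Lindlar catalyst, quinoline, EtOAc, 0 °C, stopped at 1 equiv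
Reagents that add atoms: none
Why: Lindlar semihydrogenation adds H2 syn to give the (Z)-alkene required for the chirality transfer; the poisoned catalyst and the one-equivalent end point are meant to spare the vinyl and vinyl iodide groups.

Step 15
Reactants: 20 (3R,4S,11S,12R,13S)-(Z)-allylic 12,13-diol
Product: 21 (3R,4S,11S,12R,13S)-2-(phenylselanylmethyl)-1,3-dioxolane of the 12,13-diol (11-OPiv; epimers at the acetal carbon)
Conditions: PhSeCH2CH(OEt)2, PPTS (cat.), toluene, 80 °C
Reagents that add atoms: 2,2-diethoxyethyl phenyl selenide, CCOC(C[Se]c1ccccc1)OCC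
Why: Transacetalisation onto the only free 1,2-diol forms the five-membered acetal that carries C16 and C15; even the tertiary hydroxyl takes part readily in a ring-forming acetal exchange.

Step 16
Reactants: 21 (3R,4S,11S,12R,13S)-2-(phenylselanylmethyl)-1,3-dioxolane (11-OPiv)
Product: 22 (3R,4S,11S,12S,13S)-dioxolane 11-alcohol
Conditions: DIBAL-H, CH2Cl2, −78 °C
Reagents that add atoms: none
Why: Reductive cleavage of the pivalate frees the C11 hydroxyl before any lactone is present.

Step 17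
Reactants: 22 (3R,4S,11S,12S,13S)-dioxolane 11-alcohol
Product: 23 (3R,4S,11S,12R,13S)-dioxolane 11-TBS ether
Conditions: TBSOTf, 2,6-lutidine, CH2Cl2, −78 → 0 °C
Reagents that add atoms: tert-butyldimethylsilyl trifluoromethanesulfonate, CC(C)(C)[Si](C)(C)OS(=O)(=O)C(F)(F)F
Why: Silylation of the hindered secondary alcohol gives a group that survives the thermal, enolate and coupling steps and prevents the hydroxyl from adding to the ketene acetal.

Step 18
Reactants: 23 (3R,4S,11S,12R,13S)-dioxolane 11-TBS ether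
Product: 26 (1R,3R,4S,11S,12R)-ene-lactone (seven-membered lactone with cis C13=C14; C1 bears the C2–C8 arm; C12 bears methyl and the CH(OTBS)CH=CH2 arm), via selenoxide 24 (not isolated), via ketene acetal 25 (not isolated)
Conditions: NaIO4, NaHCO3, MeOH/H2O, rt; then DBU, xylenes, 140 °C (sealed tube)
Reagents that add atoms: none
Why: Periodate oxidises the selenide, syn-elimination of PhSeOH (only the acetal C–H is β) gives the 2-methylene-1,3-dioxolane 25, and a concerted [3,3]-sigmatropic shift through C15=C16–O13–C13–C14=C1 breaks C13–O13 and forms C15–C1. The closest known reaction type is the Claisen ring expansion of 2-methylene-4-vinyl-1,3-dioxolanes to seven-membered ene-lactones, here applied to a new substrate. The lactone ring is closed by ring expansion (five-membered ketene acetal plus the two alkene carbons), not by C–O bond formation, and the new ring alkene C13=C14 is necessarily cis. C1 is set by suprafacial 1,3-chirality transfer: C15 bonds to the alkene face from which O13 leaves, so (13S) with the (Z)-alkene gives (1R), while C12 cannot change because its C–O bond is never broken. The step needs only the O13 allyl system to rearrange, which holds because O12 is homoallylic to the C9=C10 vinyl group; the silyl ether blocks orthoester formation, and base with no acid keeps the ketene acetal from hydrolysis.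

Step 19
Reactants: 26 (1R,3R,4S,11S,12R)-ene-lactone
Product: 28 (1R,3R,4S,11S,12R)-macrocyclic ene-lactone (14-membered carbocycle; (7Z); cis C13=C14; 11-OTBS; 3,4-acetonide), via B-alkyl-9-BBN borane 27 (not isolated)
Conditions: 9-BBN, THF, rt; then slow addition to Pd(dppf)Cl2 (20 mol %), AsPh3, Cs2CO3, DMF/THF/H2O, 50 °C (final 1 mM)
Reagents that add atoms: none
Why: 9-BBN should hydroborate only the terminal C9=C10 vinyl group (boron on C9), and intramolecular B-alkyl Suzuki–Miyaura coupling with the vinyl iodide closes C8–C9 with retention of alkene geometry, giving (7Z).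

Step 20
Reactants: 28 (1R,3R,4S,11S,12R)-macrocyclic ene-lactone
Product: 29 (1R,3R,4S,11S,12R)-saturated macrocyclic lactone (C13–C14 reduced)
Conditions: 2-nitrobenzenesulfonohydrazide, Et3N, CH2Cl2, rt
Reagents that add atoms: none
Why: Diimide generated in situ reduces the cis-disubstituted ring alkene much faster than the trisubstituted C7=C8 alkene, and no stereocentre is formed.

Step 21
Reactants: 29 (1R,3R,4S,11S,12R)-saturated macrocyclic lactone
Product: 32 (1R,3R,4S,11S,12R)-α-methylene lactone (11-OTBS; 3,4-acetonide), via Mannich base 30 (not isolated), via trimethylammonium iodide 31 (not isolated)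
Conditions: LDA, THF, −78 °C; Me2N+=CH2 I−, −78 → 0 °C; then MeI, CH2Cl2, rt; then DBU, rt
Reagents that add atoms: Eschenmoser's salt, C=[N+](C)C.[I-]
Why: Mannich reaction of the lactone enolate (C15 is the only enolisable position) with Eschenmoser's salt, quaternisation and Hofmann-type elimination install the C15=C17 methylene.

Step 22
Reactants: 32 (1R,3R,4S,11S,12R)-α-methylene lactone (11-OTBS; 3,4-acetonide)
Product: 33 CNP0263298.1 (target)
Conditions: HF (48 % aq.), MeCN, 0 °C → rt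
Reagents that add atoms: none
Why: Aqueous acidic fluoride removes the silyl ether and the acetonide under conditions that the α-methylene lactone and its tertiary ester should tolerate.

**Compound list**

1 | geraniol, (2E)-3,7-dimethylocta-2,6-dien-1-ol | CC(C)=CCC/C(C)=C/CO | starting material
2 | [(2R,3R)-3-methyl-3-(4-methylpent-3-en-1-yl)oxiran-2-yl]methanol | OC[C@H]1O[C@]1(C)CCC=C(C)C | intermediate
3 | (2R,3S)-1,2-dihydroxy-3,7-dimethyloct-6-en-3-yl benzoate | OC[C@@H](O)[C@@](C)(OC(=O)c1ccccc1)CCC=C(C)C | intermediate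
4 | (2R,3S)-2-hydroxy-3,7-dimethyl-1-(tosyloxy)oct-6-en-3-yl benzoate | Cc1ccc(cc1)S(=O)(=O)OC[C@@H](O)[C@@](C)(OC(=O)c2ccccc2)CCC=C(C)C | intermediate
5 | (2S)-6-methyl-2-[(2R)-oxiran-2-yl]hept-5-en-2-ol | C1O[C@H]1[C@@](C)(O)CCC=C(C)C | intermediate
6 | (4R,5S)-5,9-dimethyldec-8-en-1-yne-4,5-diol | C#CC[C@@H](O)[C@@](C)(O)CCC=C(C)C | intermediate
7 | (4S,5R)-2,2,4-trimethyl-4-(4-methylpent-3-en-1-yl)-5-(prop-2-yn-1-yl)-1,3-dioxolane | C#CC[C@H]1OC(C)(C)O[C@@]1(C)CCC=C(C)C | intermediate
8 | ozonide of 7 (5,5-dimethyl-1,2,4-trioxolan-3-yl end group) | C#CC[C@H]1OC(C)(C)O[C@@]1(C)CCC2OOC(C)(C)O2 | intermediate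
9 | 3-[(4S,5R)-2,2,4-trimethyl-5-(prop-2-yn-1-yl)-1,3-dioxolan-4-yl]propanal | C#CC[C@H]1OC(C)(C)O[C@@]1(C)CCC=O | intermediate
10 | (4S,5R)-4-[(3Z)-4-iodopent-3-en-1-yl]-2,2,4-trimethyl-5-(prop-2-yn-1-yl)-1,3-dioxolane | C#CC[C@H]1OC(C)(C)O[C@@]1(C)CC/C=C(/C)I | intermediate
11 | acrolein (prop-2-enal) | C=CC=O | starting material
12 | ethyl 2-(triphenyl-λ5-phosphanylidene)propanoate | CCOC(=O)C(C)=P(c1ccccc1)(c1ccccc1)c1ccccc1 | starting material
13 | ethyl (2E)-2-methylpenta-2,4-dienoate | C=C/C=C(\C)C(=O)OCC | intermediate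
14 | (2E)-2-methylpenta-2,4-dien-1-ol | C=C/C=C(\C)CO | intermediate
15 | [(2R,3R)-3-ethenyl-2-methyloxiran-2-yl]methanol | OC[C@@]1(C)O[C@@H]1C=C | intermediate
16 | (3S,4R)-4,5-dihydroxy-4-methylpent-1-en-3-yl 2,2-dimethylpropanoate | OC[C@@](C)(O)[C@@H](OC(=O)C(C)(C)C)C=C | intermediate
17 | (3S,4S)-4-hydroxy-4-methyl-5-oxopent-1-en-3-yl 2,2-dimethylpropanoate | O=C[C@@](C)(O)[C@@H](OC(=O)C(C)(C)C)C=C | intermediate
18 | alkynylmagnesium bromide of 10 | Br[Mg]C#CC[C@H]1OC(C)(C)O[C@@]1(C)CC/C=C(/C)I | intermediate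
19 | (3R,4S,11S,12R,13S)-propargylic 12,13-diol (11-OPiv; C9=C10 vinyl; C14≡C1; 3,4-acetonide; (7Z)-8-iodide) | C=C[C@H](OC(=O)C(C)(C)C)[C@](C)(O)[C@@H](O)C#CC[C@H]1OC(C)(C)O[C@@]1(C)CC/C=C(/C)I | intermediate
20 | (3R,4S,11S,12R,13S)-(Z)-allylic 12,13-diol (cis C14=C1) | C=C[C@H](OC(=O)C(C)(C)C)[C@](C)(O)[C@@H](O)/C=C\C[C@H]1OC(C)(C)O[C@@]1(C)CC/C=C(/C)I | intermediate
21 | (3R,4S,11S,12R,13S)-2-(phenylselanylmethyl)-1,3-dioxolane of the 12,13-diol, 11-pivalate | C=C[C@H](OC(=O)C(C)(C)C)[C@]1(C)OC(C[Se]c2ccccc2)O[C@H]1/C=C\C[C@H]3OC(C)(C)O[C@@]3(C)CC/C=C(/C)I | intermediate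
22 | (3R,4S,11S,12S,13S)-dioxolane 11-alcohol | C=C[C@H](O)[C@]1(C)OC(C[Se]c2ccccc2)O[C@H]1/C=C\C[C@H]3OC(C)(C)O[C@@]3(C)CC/C=C(/C)I | intermediate
23 | (3R,4S,11S,12R,13S)-dioxolane 11-TBS ether | C=C[C@H](O[Si](C)(C)C(C)(C)C)[C@]1(C)OC(C[Se]c2ccccc2)O[C@H]1/C=C\C[C@H]3OC(C)(C)O[C@@]3(C)CC/C=C(/C)I | intermediate
24 | selenoxide of 23 | C=C[C@H](O[Si](C)(C)C(C)(C)C)[C@]1(C)OC(C[Se](=O)c2ccccc2)O[C@H]1/C=C\C[C@H]3OC(C)(C)O[C@@]3(C)CC/C=C(/C)I | intermediate
25 | ketene acetal (2-methylene-1,3-dioxolane) | C=C[C@H](O[Si](C)(C)C(C)(C)C)[C@]1(C)OC(=C)O[C@H]1/C=C\C[C@H]2OC(C)(C)O[C@@]2(C)CC/C=C(/C)I | intermediate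
26 | (1R,3R,4S,11S,12R)-ene-lactone (seven-membered; cis C13=C14) | O=C1C[C@@H](C[C@H]2OC(C)(C)O[C@@]2(C)CC/C=C(/C)I)/C=C\[C@](C)([C@@H](O[Si](C)(C)C(C)(C)C)C=C)O1 | intermediate
27 | B-alkyl-9-BBN borane of 26 (boron on C9) | O=C1C[C@@H](C[C@H]2OC(C)(C)O[C@@]2(C)CC/C=C(/C)I)/C=C\[C@](C)([C@@H](O[Si](C)(C)C(C)(C)C)CCB3C4CCCC3CCC4)O1 | intermediate
28 | (1R,3R,4S,11S,12R)-macrocyclic ene-lactone | O=C1C[C@H]2C[C@H]3OC(C)(C)O[C@@]3(C)CC/C=C(/C)CC[C@H](O[Si](C)(C)C(C)(C)C)[C@](C)(O1)/C=C\2 | intermediate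
29 | (1R,3R,4S,11S,12R)-saturated macrocyclic lactone | O=C1C[C@H]2C[C@H]3OC(C)(C)O[C@@]3(C)CC/C=C(/C)CC[C@H](O[Si](C)(C)C(C)(C)C)[C@](C)(O1)CC2 | intermediate
30 | Mannich base (15-dimethylaminomethyl lactone) | CN(C)CC1C(=O)O[C@]2(C)CC[C@@H]1C[C@H]3OC(C)(C)O[C@@]3(C)CC/C=C(/C)CC[C@@H]2O[Si](C)(C)C(C)(C)C | intermediate
31 | trimethylammonium iodide of 30 | C[N+](C)(C)CC1C(=O)O[C@]2(C)CC[C@@H]1C[C@H]3OC(C)(C)O[C@@]3(C)CC/C=C(/C)CC[C@@H]2O[Si](C)(C)C(C)(C)C.[I-] | intermediate
32 | (1R,3R,4S,11S,12R)-α-methylene lactone, 11-TBS ether, 3,4-acetonide | C=C1C(=O)O[C@]2(C)CC[C@@H]1C[C@H]3OC(C)(C)O[C@@]3(C)CC/C=C(/C)CC[C@@H]2O[Si](C)(C)C(C)(C)C | intermediate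
33 | CNP0263298.1 | C=C1C(=O)O[C@]2(C)CC[C@@H]1C[C@@H](O)[C@@](C)(O)CC/C=C(/C)CC[C@@H]2O | target

**Totals.** Total step count: 22. Longest linear sequence: 17 steps (steps 1–7, then 13–22).

**Steps most likely to fail**

1. Step 18 (key step). The oxidative entry to the ketene acetal may fail before the rearrangement starts: the PhSeOH released can add to the electron-rich alkenes, or the ketene acetal can hydrolyse to a hydroxy acetate. The fallback is a selenium-free, base-mediated entry that sets out from 20 and comes back at 25. Diol 20 is acetalised with bromoacetaldehyde diethyl acetal (PPTS) to the 2-(bromomethyl)dioxolane pivalate F1; DIBAL-H gives the 11-alcohol F2; TBSOTf/2,6-lutidine gives the silyl ether F3; E2 dehydrobromination with KOt-Bu in THF then forms ketene acetal 25, which is heated as in step 18 to give 26.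

2. Step 19. At high dilution the intramolecular transmetalation and reductive elimination may lose to protodeboronation, β-hydride elimination or oligomerisation. The fallback changes the nucleophile and the coupling manifold, setting out from 26 and returning at 28. Hydroboration–oxidation (9-BBN; NaBO3) gives primary alcohol F4; Appel iodination (I2, PPh3, imidazole) gives iodide F5; zinc insertion (Zn, LiCl, THF) gives alkylzinc iodide F6; intramolecular Negishi coupling (Pd2(dba)3, SPhos, slow addition) closes C8–C9 to 28.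

3. Step 13. Facial selectivity may be eroded if open transition states compete with the chelate, or if the pivalate migrates to the magnesium alkoxide. The fallback replaces substrate control by reagent control, setting out from crude 19 (epimer mixture at C13) and returning at 19. The mixture is oxidised (MnO2 or Dess–Martin periodinane) to ynone F7, which is reduced by Noyori asymmetric transfer hydrogenation (RuCl(p-cymene)(TsDPEN), HCO2H/Et3N), the catalyst antipode being chosen to return (13S)-19.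

**Further compounds**

F1 | step 18 | 2-(bromomethyl)-1,3-dioxolane of the 12,13-diol, 11-pivalate | C=C[C@H](OC(=O)C(C)(C)C)[C@]1(C)OC(CBr)O[C@H]1/C=C\C[C@H]2OC(C)(C)O[C@@]2(C)CC/C=C(/C)I
F2 | step 18 | 2-(bromomethyl)-1,3-dioxolane 11-alcohol | C=C[C@H](O)[C@]1(C)OC(CBr)O[C@H]1/C=C\C[C@H]2OC(C)(C)O[C@@]2(C)CC/C=C(/C)I
F3 | step 18 | 2-(bromomethyl)-1,3-dioxolane 11-TBS ether | C=C[C@H](O[Si](C)(C)C(C)(C)C)[C@]1(C)OC(CBr)O[C@H]1/C=C\C[C@H]2OC(C)(C)O[C@@]2(C)CC/C=C(/C)I
F4 | step 19 | primary alcohol from hydroboration–oxidation of 26 (9-OH) | O=C1C[C@@H](C[C@H]2OC(C)(C)O[C@@]2(C)CC/C=C(/C)I)/C=C\[C@](C)([C@@H](O[Si](C)(C)C(C)(C)C)CCO)O1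
F5 | step 19 | primary iodide (9-iodo) | O=C1C[C@@H](C[C@H]2OC(C)(C)O[C@@]2(C)CC/C=C(/C)I)/C=C\[C@](C)([C@@H](O[Si](C)(C)C(C)(C)C)CCI)O1
F6 | step 19 | alkylzinc iodide (zinc on C9) | O=C1C[C@@H](C[C@H]2OC(C)(C)O[C@@]2(C)CC/C=C(/C)I)/C=C\[C@](C)([C@@H](O[Si](C)(C)C(C)(C)C)CC[Zn]I)O1
F7 | step 13 | 13-ynone (12-hydroxy-13-oxo-14-yne; 11-OPiv) | C=C[C@H](OC(=O)C(C)(C)C)[C@](C)(O)C(=O)C#CC[C@H]1OC(C)(C)O[C@@]1(C)CC/C=C(/C)I
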